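Isochromene numbering is used (O2, C1H2, C3 bearing propenyl, C4, C4a, C5–C8, C8a). The route rests on cutting the C7–C8 bond of the cyclohexenone ring, whose tertiary α-ketol C8(=O)–C7(OH)(CH3) joins two acceptor carbons. An N-heterocyclic-carbene-catalysed intramolecular crossed benzoin reaction turns the formyl carbon C8 into an acyl-anion equivalent that adds to the C7 methyl ketone. This closes the carbocycle onto the finished 2H-pyran and creates the C7 carbinol next to the pre-set C6 ester stereocentre in one operation. The precursor is a monocyclic 6-propenyl-2H-pyran-3-carbaldehyde carrying at C4 an (S)-2-aroyloxy-3-oxobutyl chain.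

Key step: step 11

Assumption: the 6-alkenyl-2H-pyran-3-carbaldehyde made in step 10 is taken to rest as the closed valence tautomer (a vinylogous formate, ring oxygen conjugated to the formyl group through the diene), as the same ring does in the target.

Step 1
Reactants: 1 2,4-dihydroxy-6-methylbenzaldehyde
Product: 2 2-hydroxy-6-methyl-4-(triisopropylsilyloxy)benzaldehyde
Conditions: TIPSCl (1.05 equiv), imidazole, DMF, 0 °C to rt
Reagents that add atoms: triisopropylsilyl chloride, CC(C)[Si](Cl)(C(C)C)C(C)C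
Why: Regioselective O-silylation, because the 2-OH is hydrogen-bonded to the formyl group and only the free para 4-OH should react.

Step 2
Reactants: 2 2-hydroxy-6-methyl-4-(triisopropylsilyloxy)benzaldehyde
Product: 3 2-methoxy-6-methyl-4-(triisopropylsilyloxy)benzaldehyde
Conditions: MeI, K2CO3, acetone, 40 °C
Reagents that add atoms: iodomethane, CI
Why: Williamson O-methylation of the chelated phenol, with the bulky aryl TIPS ether expected to tolerate carbonate in acetone.

Step 3
Reactants: 3 2-methoxy-6-methyl-4-(triisopropylsilyloxy)benzaldehyde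
Product: 4 2-methoxy-6-methyl-4-(triisopropylsilyloxy)benzoic acid
Conditions: NaClO2, NaH2PO4, 2-methyl-2-butene, t-BuOH/THF/H2O, rt
Reagents that add atoms: sodium chlorite, [Na+].[O-]Cl=O
Why: Pinnick oxidation gives the hindered acid without ester hydrolysis, and the alkene scavenger protects the electron-rich ring from chlorination.

Step 4
Reactants: 5 methyl (2R)-oxirane-2-carboxylate
Product: 7 methyl (2R)-2-hydroxypent-4-ynoate, via C-silyl alkyne 6 (not isolated)
Conditions: Me3SiC≡CH, n-BuLi, THF, −78 °C; BF3·OEt2, then 5, −78 °C; crude product K2CO3 (cat.), MeOH, 0 °C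
Reagents that add atoms: ethynyltrimethylsilane, C#C[Si](C)(C)C
Why: BF3-mediated alkynylation opens the terminal epoxide by SN2 at CH2, so the C2 stereocentre is untouched and the ester survives at −78 °C; methanolysis then removes the C-silyl group.

Step 5
Reactants: 7 methyl (2R)-2-hydroxypent-4-ynoate
Product: 8 (2R)-2-hydroxy-N-methoxy-N-methylpent-4-ynamide
Conditions: MeNH(OMe)·HCl, i-PrMgCl (excess), THF, −20 to 0 °C
Reagents that add atoms: N,O-dimethylhydroxylamine hydrochloride, CNOC.Cl
Why: Weinreb amide formation by aminolysis of the ester with the magnesium amide, which does not touch the carbinol centre.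

Step 6
Reactants: 8 (2R)-2-hydroxy-N-methoxy-N-methylpent-4-ynamide, 4 2-methoxy-6-methyl-4-(triisopropylsilyloxy)benzoic acid
Product: 9 (2S)-1-[methoxy(methyl)amino]-1-oxopent-4-yn-2-yl 2-methoxy-6-methyl-4-(triisopropylsilyloxy)benzoate
Conditions: PPh3, DIAD, toluene, 0 °C to rt
Reagents that add atoms: none
Why: Mitsunobu esterification uses the hindered di-ortho-substituted acid as the nucleophile, and SN2 inversion at the activated α-carbinol sets the (S) centre that becomes C6.

Step 7
Reactants: 9 (2S)-1-[methoxy(methyl)amino]-1-oxopent-4-yn-2-yl 2-methoxy-6-methyl-4-(triisopropylsilyloxy)benzoate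
Product: 10 (3S)-2-oxohex-5-yn-3-yl 2-methoxy-6-methyl-4-(triisopropylsilyloxy)benzoate
Conditions: MeMgBr (1.5 equiv), THF, −78 to −30 °C; cold aq. NH4Cl quench
Reagents that add atoms: methylmagnesium bromide, C[Mg]Br
Why: Weinreb ketone synthesis, in which the chelated tetrahedral intermediate prevents over-addition and base-induced epimerisation, and the di-ortho-substituted aryl ester is too hindered to react.

Step 8
Reactants: 10 (3S)-2-oxohex-5-yn-3-yl 2-methoxy-6-methyl-4-(triisopropylsilyloxy)benzoate, 11 (E)-but-2-enoyl chloride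
Product: 12 (3S,8E)-2,7-dioxodec-8-en-5-yn-3-yl 2-methoxy-6-methyl-4-(triisopropylsilyloxy)benzoate
Conditions: PdCl2(PPh3)2 (2 mol%), CuI (4 mol%), Et3N (1.3 equiv), THF, 0 °C to rt
Reagents that add atoms: none
Why: Acyl Sonogashira coupling of the terminal alkyne with the acid chloride gives the cross-conjugated ynone under conditions that tolerate the methyl ketone and esters.

Step 9
Reactants: 12 (3S,8E)-2,7-dioxodec-8-en-5-yn-3-yl 2-methoxy-6-methyl-4-(triisopropylsilyloxy)benzoate
Product: 13 (3S,5Z,8E)-5-iodo-2,7-dioxodeca-5,8-dien-3-yl 2-methoxy-6-methyl-4-(triisopropylsilyloxy)benzoate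
Conditions: NaI (2 equiv), AcOH, 23 °C, short reaction time
Reagents that add atoms: sodium iodide, [Na+].[I-]
Why: Conjugate hydroiodination of the ynone, where iodide adds to the β-carbon and anti protonation of the allenol should give the (Z)-β-iodoenone with iodine cis to the carbonyl.

Step 10
Reactants: 13 (3S,5Z,8E)-5-iodo-2,7-dioxodeca-5,8-dien-3-yl 2-methoxy-6-methyl-4-(triisopropylsilyloxy)benzoate, 14 2-bromo-3,3-diethoxyprop-1-ene
Product: 19 (2S)-1-{3-formyl-6-[(E)-prop-1-enyl]-2H-pyran-4-yl}-3-oxobutan-2-yl 2-methoxy-6-methyl-4-(triisopropylsilyloxy)benzoate, via vinyllithium 15 (not isolated), via vinylzinc bromide 16 (not isolated), via dienone acetal 17 (not isolated), via oxatriene aldehyde 18 (not isolated)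
Conditions: 14, t-BuLi (2 equiv per 14), Et2O/THF, −78 °C; ZnBr2, −78 to 0 °C; 13, Pd(PPh3)4 (5 mol%), THF, 0 to 23 °C; then 1 M aq. HCl, THF, 0 °C
Reagents that add atoms: water, O
Why: Negishi coupling of the ketone-tolerant α-acrolein-acetal zinc reagent proceeds with retention at the (Z)-iodoenone, so the new vinyl group sits cis to the C3 carbonyl; mild acid then unmasks the formyl group and the (Z)-1-oxatriene closes by oxa-6π electrocyclisation to the push–pull 2H-pyran.

Step 11
Reactants: 19 (2S)-1-{3-formyl-6-[(E)-prop-1-enyl]-2H-pyran-4-yl}-3-oxobutan-2-yl 2-methoxy-6-methyl-4-(triisopropylsilyloxy)benzoate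
Product: 20 (6S,7S)-7-hydroxy-7-methyl-8-oxo-3-[(E)-prop-1-enyl]-5,6,7,8-tetrahydro-1H-isochromen-6-yl 2-methoxy-6-methyl-4-(triisopropylsilyloxy)benzoate
Conditions: aminoindanol-derived N-pentafluorophenyl triazolium tetrafluoroborate (15 mol%, the enantiomer that directs Re-face attack on the C7 ketone), i-Pr2NEt (15 mol%), toluene, 23 °C
Reagents that add atoms: none
Why: The carbene adds to the formyl carbon C8 to give the Breslow intermediate, whose nucleophilic C8 attacks the C7 methyl ketone; proton transfer and loss of the carbene then leave the C8 ketone and the C7 tertiary alcohol. The closest known reaction type is the intramolecular crossed aldehyde–ketone benzoin cyclisation that gives six-membered tertiary α-ketols under chiral triazolium catalysis. The carbocycle C4a–C5–C6–C7–C8–C8a closes by 6-exo-trig addition of C8 to the C7 carbonyl. The new C7 centre is set by the catalyst (Re-face attack gives 7S) and should be reinforced by the C6 centre through a polar Felkin–Anh half-chair, with the ester pseudo-equatorial and anti to the forming bond and the methyl group pseudo-equatorial, which places the new hydroxyl cis to the ester. The step needs acyl-anion rather than homoenolate reactivity of the conjugated aldehyde, which the electron-poor N-aryl triazolium, the fully substituted β-carbon C4a and the aprotic medium should secure. It also needs C6 to survive, which the weak amine base allows, and after ring closure C6 is no longer α to a ketone.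

Step 12
Reactants: 20 (6S,7S)-7-hydroxy-7-methyl-8-oxo-3-[(E)-prop-1-enyl]-5,6,7,8-tetrahydro-1H-isochromen-6-yl 2-methoxy-6-methyl-4-(triisopropylsilyloxy)benzoate
Product: 21 comazaphilone G
Conditions: TBAF (1.1 equiv), AcOH (1.2 equiv), THF, 0 °C
Reagents that add atoms: none
Why: Buffered fluoride desilylation cleaves the aryl silyl ether para to the ester carbonyl without exposing the base-sensitive β-acyloxy enone to free alkoxide or fluoride base.

Compound list
1 | 2,4-dihydroxy-6-methylbenzaldehyde | Cc1cc(O)cc(O)c1C=O | starting material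
2 | 2-hydroxy-6-methyl-4-(triisopropylsilyloxy)benzaldehyde | Cc1cc(O[Si](C(C)C)(C(C)C)C(C)C)cc(O)c1C=O | intermediate
3 | 2-methoxy-6-methyl-4-(triisopropylsilyloxy)benzaldehyde | Cc1cc(O[Si](C(C)C)(C(C)C)C(C)C)cc(OC)c1C=O | intermediate
4 | 2-methoxy-6-methyl-4-(triisopropylsilyloxy)benzoic acid | Cc1cc(O[Si](C(C)C)(C(C)C)C(C)C)cc(OC)c1C(=O)O | intermediate
5 | methyl (2R)-oxirane-2-carboxylate | COC(=O)[C@H]1CO1 | starting material
6 | methyl (2R)-2-hydroxy-5-(trimethylsilyl)pent-4-ynoate (not isolated) | COC(=O)[C@H](O)CC#C[Si](C)(C)C | intermediate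
7 | methyl (2R)-2-hydroxypent-4-ynoate | COC(=O)[C@H](O)CC#C | intermediate
8 | (2R)-2-hydroxy-N-methoxy-N-methylpent-4-ynamide | CON(C)C(=O)[C@H](O)CC#C | intermediate
9 | (2S)-1-[methoxy(methyl)amino]-1-oxopent-4-yn-2-yl 2-methoxy-6-methyl-4-(triisopropylsilyloxy)benzoate | CON(C)C(=O)[C@@H](OC(=O)c1c(C)cc(O[Si](C(C)C)(C(C)C)C(C)C)cc1OC)CC#C | intermediate
10 | (3S)-2-oxohex-5-yn-3-yl 2-methoxy-6-methyl-4-(triisopropylsilyloxy)benzoate | CC(=O)[C@@H](OC(=O)c1c(C)cc(O[Si](C(C)C)(C(C)C)C(C)C)cc1OC)CC#C | intermediate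
11 | (E)-but-2-enoyl chloride | C/C=C/C(=O)Cl | starting material
12 | (3S,8E)-2,7-dioxodec-8-en-5-yn-3-yl 2-methoxy-6-methyl-4-(triisopropylsilyloxy)benzoate | C/C=C/C(=O)C#CC[C@H](OC(=O)c1c(C)cc(O[Si](C(C)C)(C(C)C)C(C)C)cc1OC)C(C)=O | intermediate
13 | (3S,5Z,8E)-5-iodo-2,7-dioxodeca-5,8-dien-3-yl 2-methoxy-6-methyl-4-(triisopropylsilyloxy)benzoate | C/C=C/C(=O)/C=C(\I)C[C@H](OC(=O)c1c(C)cc(O[Si](C(C)C)(C(C)C)C(C)C)cc1OC)C(C)=O | intermediate
14 | 2-bromo-3,3-diethoxyprop-1-ene | C=C(Br)C(OCC)OCC | starting material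
15 | (3,3-diethoxyprop-1-en-2-yl)lithium (not isolated) | [Li]C(=C)C(OCC)OCC | intermediate
16 | (3,3-diethoxyprop-1-en-2-yl)zinc bromide (not isolated) | Br[Zn]C(=C)C(OCC)OCC | intermediate
17 | (3S,5Z,8E)-5-(3,3-diethoxyprop-1-en-2-yl)-2,7-dioxodeca-5,8-dien-3-yl 2-methoxy-6-methyl-4-(triisopropylsilyloxy)benzoate (not isolated) | C/C=C/C(=O)/C=C(\C(=C)C(OCC)OCC)C[C@H](OC(=O)c1c(C)cc(O[Si](C(C)C)(C(C)C)C(C)C)cc1OC)C(C)=O | intermediate
18 | (3S,5Z,8E)-5-(3-oxoprop-1-en-2-yl)-2,7-dioxodeca-5,8-dien-3-yl 2-methoxy-6-methyl-4-(triisopropylsilyloxy)benzoate (not isolated) | C/C=C/C(=O)/C=C(\C(=C)C=O)C[C@H](OC(=O)c1c(C)cc(O[Si](C(C)C)(C(C)C)C(C)C)cc1OC)C(C)=O | intermediate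
19 | (2S)-1-{3-formyl-6-[(E)-prop-1-enyl]-2H-pyran-4-yl}-3-oxobutan-2-yl 2-methoxy-6-methyl-4-(triisopropylsilyloxy)benzoate | C/C=C/C1=CC(C[C@H](OC(=O)c2c(C)cc(O[Si](C(C)C)(C(C)C)C(C)C)cc2OC)C(C)=O)=C(C=O)CO1 | intermediate
20 | (6S,7S)-7-hydroxy-7-methyl-8-oxo-3-[(E)-prop-1-enyl]-5,6,7,8-tetrahydro-1H-isochromen-6-yl 2-methoxy-6-methyl-4-(triisopropylsilyloxy)benzoate | C/C=C/C1=CC2=C(CO1)C(=O)[C@@](C)(O)[C@@H](OC(=O)c1c(C)cc(O[Si](C(C)C)(C(C)C)C(C)C)cc1OC)C2 | intermediate
21 | comazaphilone G, (6S,7S)-7-hydroxy-7-methyl-8-oxo-3-[(E)-prop-1-enyl]-5,6,7,8-tetrahydro-1H-isochromen-6-yl 4-hydroxy-2-methoxy-6-methylbenzoate | C/C=C/C1=CC2=C(CO1)C(=O)[C@@](C)(O)[C@@H](OC(=O)c1c(C)cc(O)cc1OC)C2 | target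

Total step count: 12. Longest linear sequence: 10 steps (steps 1–3 and 6–12, from compound 1).

Steps most likely to fail

1. Step 11. The Breslow intermediate of the conjugated aldehyde may leak into the homoenolate manifold (β-protonation, then loss of the ring oxygen from C1 and opening of the pyran), or the catalyst may discriminate the two faces of the C7 ketone poorly. Fallback, from 19 back to 20: the same C7–C8 bond would be made reductively instead of by acyl-anion catalysis. Bu3SnH with AIBN in benzene at 80 °C should add the stannyl radical to the formyl oxygen, and the O-stannyl ketyl radical should cyclise onto the C7 ketone (radical pinacol cyclisation) to give the 8-O-tributylstannyl ether of the cis-7,8-diol F1. Hydrolytic work-up on silica should give the cis-7,8-diol F2, with C7 epimers separated at this stage if needed. MnO2 in CH2Cl2 should then oxidise only the allylic secondary C8 carbinol and return to 20.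

2. Step 10. The acid used to unmask the formyl group may erode the (Z)-dienone geometry or degrade the transient α-methylene aldehyde before it electrocyclises, and the organozinc preparation adds a strongly basic stage. Fallback, from 13 back to 19: carbon C8 would be carried at the alcohol oxidation level so that no acetal hydrolysis is needed. Stille coupling of 13 with 2-(tributylstannyl)prop-2-en-1-ol (Pd2(dba)3, AsPh3, CuI, NMP, rt) should give the dienone allylic alcohol (3S,5Z,8E)-5-(3-hydroxyprop-1-en-2-yl)-2,7-dioxodeca-5,8-dien-3-yl 2-methoxy-6-methyl-4-(triisopropylsilyloxy)benzoate F3. MnO2 in CH2Cl2 should oxidise the primary allylic alcohol to the oxatriene aldehyde 18 under neutral conditions, which closes to 19.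

3. Step 8. Triethylamine may dehydrochlorinate the acid chloride to a vinylketene, and the amine may isomerise the ynone or trigger β-elimination of the C6 carboxylate from the propargylic position. Fallback, from 10 back to 12: the ynone would be reached through the alcohol oxidation level without an acid chloride. Zn(OTf)2/Et3N-mediated addition of the terminal alkyne of 10 to (E)-but-2-enal (toluene, rt) should give the propargylic alcohol (3S,8E)-7-hydroxy-2-oxodec-8-en-5-yn-3-yl 2-methoxy-6-methyl-4-(triisopropylsilyloxy)benzoate F4 as a mixture of carbinol epimers. MnO2 in CH2Cl2 should then give 12.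

Further compounds
F1 | step 11 | (6S,7S,8R)-7-hydroxy-7-methyl-3-[(E)-prop-1-enyl]-8-(tributylstannyloxy)-5,6,7,8-tetrahydro-1H-isochromen-6-yl 2-methoxy-6-methyl-4-(triisopropylsilyloxy)benzoate | C/C=C/C1=CC2=C(CO1)[C@@H](O[Sn](CCCC)(CCCC)CCCC)[C@@](C)(O)[C@@H](OC(=O)c1c(C)cc(O[Si](C(C)C)(C(C)C)C(C)C)cc1OC)C2
F2 | step 11 | (6S,7R,8R)-7,8-dihydroxy-7-methyl-3-[(E)-prop-1-enyl]-5,6,7,8-tetrahydro-1H-isochromen-6-yl 2-methoxy-6-methyl-4-(triisopropylsilyloxy)benzoate (7,8-cis diol) | C/C=C/C1=CC2=C(CO1)[C@@H](O)[C@@](C)(O)[C@@H](OC(=O)c1c(C)cc(O[Si](C(C)C)(C(C)C)C(C)C)cc1OC)C2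
F3 | step 10 | (3S,5Z,8E)-5-(3-hydroxyprop-1-en-2-yl)-2,7-dioxodeca-5,8-dien-3-yl 2-methoxy-6-methyl-4-(triisopropylsilyloxy)benzoate | C/C=C/C(=O)/C=C(\C(=C)CO)C[C@H](OC(=O)c1c(C)cc(O[Si](C(C)C)(C(C)C)C(C)C)cc1OC)C(C)=O
F4 | step 8 | (3S,8E)-7-hydroxy-2-oxodec-8-en-5-yn-3-yl 2-methoxy-6-methyl-4-(triisopropylsilyloxy)benzoate | C/C=C/C(O)C#CC[C@H](OC(=O)c1c(C)cc(O[Si](C(C)C)(C(C)C)C(C)C)cc1OC)C(C)=O
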